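## Analysis of the target

The target 21 is (2S,3R,5R)-3-bromo-2-[(E)-2-bromoethenyl]-5-[(2R)-2-bromo-1-chloropropan-2-yl]-2-methyloxolane, a C10 polyhalogenated monoterpene with one ring. The ring is numbered O1, C2, C3, C4, C5 throughout. C2 is a fully substituted ether carbon with a methyl and an (E)-2-bromoethenyl group. C3 is a secondary bromide, C4 a methylene group, and C5 an ether methine carrying an acyclic quaternary carbon with Br, CH3 and CH2Cl. There are four stereocentres. The C2 methyl group, the C3 bromine and the C5 side chain lie on one face of the ring, and the bromoethenyl group lies on the other.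

The sensitive groups are:
- the tertiary bromide, which is vicinal to CH2Cl and β to O1 (ionisation, elimination, 1,2-halogen shift);
- the secondary bromide next to a quaternary carbon (elimination towards C4);
- the alkenyl bromide.

The synthesis is hard for three reasons. The molecule has no carbonyl handle. The C3 bromine sits on the more crowded face. The side chain has bromine on the tertiary and chlorine on the primary carbon, the reverse of what electrophilic bromochlorination of an isopropenyl group gives.

The strategy rests on C4. If C3 is a ketone, C4 can be a carbenoid carbon, and the C5–H bond is an ether C–H bond five atoms away (C4, C3, C2, O1, C5). The ring can therefore be closed by C4–C5 bond formation on a tertiary ether in which C2 is already fixed.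

## Retrosynthetic reasoning

**Side-chain halogens (21 ⇒ 20 ⇒ 19).** The primary C–Cl bond is cut first, then the tertiary C–Br bond. A tertiary bromide of defined configuration cannot be made by direct substitution on an open chain. The one stereospecific entry is backside opening of a 2,2-disubstituted epoxide at its tertiary carbon. Epoxide 19 therefore gives bromohydrin 20 with inversion, and the primary hydroxyl of 20 is then exchanged for chloride. Forward, bromide must attack the tertiary and not the primary epoxide carbon, and the last substitution must leave the neighbouring tertiary bromide where it is.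

**Side-chain carbon skeleton (19 ⇒ 18 ⇒ 17 ⇒ 15).** The bond between the side-chain carbon and its CH2 group is cut. Methyl ketone 17 is an α-alkoxy ketone, so a chloromethyl–magnesium nucleophile can add under chelate control between the ketone oxygen and O1. This sets the tertiary carbinol of 18 from the C5 stereocentre, and 18 closes to 19 without touching that centre. Ketone 17 comes from the isopropenyl group of 15 by ozonolysis.

**Bromoethenyl group (15 ⇒ 13).** The alkenyl C–Br and C–H bonds are cut back to the terminal alkyne of 13. Hydrozirconation–bromination gives only the E isomer. It is placed before the ozonolysis and before any ketone, epoxide or tertiary halide exists, because the zirconium hydride would not tolerate those groups.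

**C3 bromide (13 ⇒ 11 ⇒ 10 ⇒ 9).** The C3–Br bond is cut to the C3 alcohol with the opposite configuration (hydroxyl trans to the C2 methyl), so that one inversion puts bromine on the methyl face. The displacement is done while C2 still carries the slim ethynyl group. The alcohol comes from ketone 9. The substrate alone should direct hydride to the face away from the methyl and isopropenyl groups, which gives the wrong epimer. The reduction is therefore put under catalyst control.

**Ring (9 ⇒ 8), the key disconnection.** The C4–C5 bond is cut. Diazoketone 8 carries the carbenoid precursor at C4 and a methallyl ether whose O–CH2 hydrogens are both allylic and α to oxygen. Insertion closes the oxolan-3-one and creates C5. The ketone it leaves at C3 is the handle for the bromide, and the isopropenyl group it leaves at C5 is the handle for the side chain.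

**Cyclisation substrate (8 ⇒ 6 ⇒ 5 ⇒ 3 + 4; 3 ⇒ 1 + 2).** The diazoketone comes from acid 6 by diazomethylation of its chloride. The acid comes from ester 5, and the ether from tertiary alcohol 3 and methallyl bromide 4. The C2 stereocentre is set first, by catalytic asymmetric alkynylation of pyruvate 1 with silylacetylene 2. A triisopropylsilyl cap is used because a trimethylsilyl alkyne would not survive the hydroxide saponification.

## Alternatives that were turned down

**Alternative 1:** Prins–pinacol ring construction. C4–C5 and C2–C3 are cut together, which leads to the 1,3-dioxolane acetal A2. In A2 the halogenated side chain sits on the acetal carbon, and the diol part holds the alkynyl carbinol and a vinyl carbinol. Forward, SnCl4 ionises A2 to an oxocarbenium ion, the vinyl group adds to it (C4–C5), and the oxanyl cation contracts by 1,2-shift of the oxygen-bearing quaternary carbon (C2–C3) to the all-cis 3-acetyloxolane A1.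
- For it: one step makes the ring, two ring bonds and the C3 and C5 stereocentres with a well-established all-cis outcome, and the route is convergent.
- Against it: A2 needs the tertiary bromide stereocentre before the ring is made, and then exposes it to a strong Lewis acid next to a cationic centre. Its diol part needs two adjacent fully substituted carbinol carbons. The acetyl group of A1 must be degraded to oxygen and then replaced by bromine with net retention, which means two inversions at the hindered C3.
- Comparison: A1 is stronger on the stereochemical certainty of the ring-forming event. The chosen route keeps every halogen out of the ring-forming step, leaves a C3 ketone that needs one inversion only, and reaches its cyclisation substrate 8 in four steps.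

**Alternative 2:** Ring-closing metathesis with selection between diastereotopic groups. The C3=C4 bond is cut, giving triene A4, the ether of a divinyl methyl carbinol with a chiral allylic alcohol. Forward, second-generation Grubbs catalyst joins the allylic vinyl group to one of the two diastereotopic vinyl groups with loss of ethylene, giving the 2,5-dihydrofuran A3.
- For it: the closure is short, robust and needs no diazo compound, and C2 is created without an enantioselective step at a quaternary carbon.
- Against it: the group selection must be relayed from C5 across the forming ring and only distinguishes methyl from vinyl. A3 has a C3=C4 alkene with no polar bias, so adding HBr with bromine at C3 on the methyl face has no control element. The remaining vinyl group must be cut to one carbon and rebuilt as bromoethenyl in the presence of the ring alkene. The hindered bis-allylic tertiary ether A4 is itself hard to make.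
- Comparison: it is stronger in brevity and in the reliability of the ring closure. The chosen strategy delivers an oxygen at C3, which settles where bromine goes, and an alkyne at C2, which becomes the bromoethenyl group in one operation.

**Alternative 3:** Cyclobutanone and Baeyer–Villiger oxidation. O1 is cut out of the ring: lactone A5 comes from cyclobutanone A6, which comes from a ketene–enol ether cycloaddition. Forward, a peracid inserts oxygen between the carbonyl carbon and the quaternary α-carbon of A6 with retention, giving A5.
- For it: the regiochemistry and stereospecificity of the oxygen insertion are very reliable, the C2/C3 relation is set in the cycloaddition, and no metal carbenoid is involved.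
- Against it: A6 is racemic unless an auxiliary is added. In A5 the future C5 is a lactone carbonyl, so the three-carbon side chain must be added as a nucleophile and the lactol reduced through an oxocarbenium ion, with little control from the distant substituents. The vinyl group again needs a one-carbon degradation and rebuild.
- Comparison: its key step is more certain than a carbenoid insertion. The chosen strategy forms C5 together with its side-chain carbon skeleton in the ring closure and takes the absolute configuration from a catalytic step at the very start.

Key step: step 5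

Assumption: the enantiomer of the amino alcohol ligand in step 1 is taken to be the one that delivers (S)-3.

## Route

Step 1
Reactants: 1 ethyl pyruvate; 2 (triisopropylsilyl)acetylene
Product: 3 ethyl (2S)-2-hydroxy-2-methyl-4-(triisopropylsilyl)but-3-ynoate
Conditions: Zn(OTf)2 (20 mol %), threo-3-(tert-butyldimethylsilyloxy)-2-(dimethylamino)-1-(4-nitrophenyl)propan-1-ol (22 mol %, the enantiomer leading to (S)-3 being chosen by trial), Et3N (30 mol %), toluene, 70 °C, slow addition of 1
Reagents that add atoms: none
Why: Catalytic asymmetric alkynylation of an α-keto ester: the zinc acetylide formed from 2 adds to the ketone carbonyl of 1 inside the chiral zinc amino alkoxide complex, which selects the face leading to the (S)-carbinol. Slow addition of 1 limits its self-aldol reaction.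

Step 2
Reactants: 3 ethyl (2S)-2-hydroxy-2-methyl-4-(triisopropylsilyl)but-3-ynoate; 4 3-bromo-2-methylpropene
Product: 5 ethyl (2S)-2-methyl-2-[(2-methylprop-2-en-1-yl)oxy]-4-(triisopropylsilyl)but-3-ynoate
Conditions: NaH, Bu4NI (cat.), THF/DMF, 0 °C → rt
Reagents that add atoms: none
Why: Williamson etherification of the tertiary alkoxide with a reactive allylic bromide; the stereocentre has no acidic hydrogen and is untouched, and the low temperature avoids loss of acetylide from the alkoxide.

Step 3
Reactants: 5 ethyl (2S)-2-methyl-2-[(2-methylprop-2-en-1-yl)oxy]-4-(triisopropylsilyl)but-3-ynoate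
Product: 6 (2S)-2-methyl-2-[(2-methylprop-2-en-1-yl)oxy]-4-(triisopropylsilyl)but-3-ynoic acid
Conditions: LiOH·H2O, THF/MeOH/H2O, rt; then aq. HCl to pH 3
Reagents that add atoms: lithium hydroxide, [Li+].[OH-]
Why: Saponification of the ester; the triisopropylsilyl alkyne withstands hydroxide, which a trimethylsilyl alkyne would not. If needed, the acid can be brought to full enantiopurity by crystallising its salt with a chiral amine.

Step 4
Reactants: 6 (2S)-2-methyl-2-[(2-methylprop-2-en-1-yl)oxy]-4-(triisopropylsilyl)but-3-ynoic acid
Product: 8 (3S)-1-diazo-3-methyl-3-[(2-methylprop-2-en-1-yl)oxy]-5-(triisopropylsilyl)pent-4-yn-2-one, via acid chloride 7 (not isolated)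
Conditions: (COCl)2, DMF (cat.), CH2Cl2, 0 °C; evaporate; CH2N2 (3 equiv), Et2O, 0 °C
Reagents that add atoms: oxalyl chloride, ClC(=O)C(Cl)=O; diazomethane, C=[N+]=[N-]
Why: Acylation of diazomethane by the acid chloride (first stage of the Arndt–Eistert sequence), with excess diazomethane taking up the HCl. The quaternary α-carbon excludes ketene formation and epimerisation.

Step 5
Reactants: 8 (3S)-1-diazo-3-methyl-3-[(2-methylprop-2-en-1-yl)oxy]-5-(triisopropylsilyl)pent-4-yn-2-one
Product: 9 (2S,5R)-2-methyl-5-(prop-1-en-2-yl)-2-[(triisopropylsilyl)ethynyl]oxolan-3-one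
Conditions: Rh2(OAc)4 (1 mol %), CH2Cl2, rt, slow addition of 8 by syringe pump
Reagents that add atoms: none
Why: Rh2(OAc)4 expels dinitrogen from 8 and gives an electrophilic rhodium carbenoid at C4. The carbenoid inserts into one of the two diastereotopic O–CH2 hydrogens five atoms away through a three-centre, hydride-transfer-like transition state; the closest known reaction is the dirhodium carboxylate-catalysed 1,5 C–H insertion of α-alkoxy diazoketones to oxolan-3-ones. The new C4–C5 bond closes the five-membered ring by 1,5-insertion, with C4, C3, C2, O1, C5 and the migrating hydrogen in a chair-like array. The new stereocentre C5 is controlled by C2: the isopropenyl group and the C2 methyl group should sit pseudo-equatorial and the rod-like silylalkyne pseudo-axial, which places methyl and isopropenyl cis (5R). The step needs insertion to win over addition to the methallyl double bond and over Wolff rearrangement. Insertion is favoured because the C–H bond is activated twice (ether oxygen and allylic position) and the five-membered transition state is preferred to the bicyclo[4.1.0] cyclopropane; slow addition suppresses carbene dimers. The alkyne cannot be reached by the carbenoid without forming a three- or four-membered ring, and the quaternary C2 cannot epimerise.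

Step 6
Reactants: 9 (2S,5R)-2-methyl-5-(prop-1-en-2-yl)-2-[(triisopropylsilyl)ethynyl]oxolan-3-one
Product: 10 (2S,3S,5R)-2-methyl-5-(prop-1-en-2-yl)-2-[(triisopropylsilyl)ethynyl]oxolan-3-ol
Conditions: (R)-2-methyl-CBS-oxazaborolidine [(3aR)-1-methyl-3,3-diphenyltetrahydro-1H,3H-pyrrolo[1,2-c][1,3,2]oxazaborole] (20 mol %), catecholborane, toluene, −78 → −40 °C; then MeOH, aq. NaOH
Reagents that add atoms: none
Why: Corey–Bakshi–Shibata reduction: the catalyst binds the ketone with the quaternary C2 as the large and C4 as the small flank and delivers hydride to the face of the methyl group, giving the (3S)-alcohol with hydroxyl trans to methyl. Catalyst control is needed because the substrate alone should send hydride to the opposite face; catecholborane at low temperature leaves the alkene and alkyne alone.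

Step 7
Reactants: 10 (2S,3S,5R)-2-methyl-5-(prop-1-en-2-yl)-2-[(triisopropylsilyl)ethynyl]oxolan-3-ol
Product: 11 (2S,3S,5R)-2-ethynyl-2-methyl-5-(prop-1-en-2-yl)oxolan-3-ol
Conditions: Bu4NF, THF, 0 °C → rt
Reagents that add atoms: none
Why: Fluoride cleaves the C(sp)–Si bond; it is done at the alcohol stage, before any base-sensitive halide is present.

Step 8
Reactants: 11 (2S,3S,5R)-2-ethynyl-2-methyl-5-(prop-1-en-2-yl)oxolan-3-ol
Product: 13 (2S,3R,5R)-3-bromo-2-ethynyl-2-methyl-5-(prop-1-en-2-yl)oxolane, via triflate 12 (not isolated)
Conditions: Tf2O, pyridine, CH2Cl2, −30 °C; then Bu4NBr, toluene, −30 °C → rt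
Reagents that add atoms: trifluoromethanesulfonic anhydride, O=S(=O)(OS(=O)(=O)C(F)(F)F)C(F)(F)F; tetrabutylammonium bromide, CCCC[N+](CCCC)(CCCC)CCCC.[Br-]
Why: SN2 displacement of the secondary triflate by bromide with inversion puts bromine on the methyl face (3R). The adjacent C–O bond disfavours ionisation, and soluble bromide in a non-polar medium favours substitution over elimination.

Step 9
Reactants: 13 (2S,3R,5R)-3-bromo-2-ethynyl-2-methyl-5-(prop-1-en-2-yl)oxolane
Product: 15 (2S,3R,5R)-3-bromo-2-[(E)-2-bromoethenyl]-2-methyl-5-(prop-1-en-2-yl)oxolane, via alkenylzirconocene chloride 14 (not isolated)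
Conditions: Cp2Zr(H)Cl, THF, rt, 20 min; then N-bromosuccinimide, 0 °C
Reagents that add atoms: chlorobis(cyclopentadienyl)hydridozirconium, [H][Zr](Cl)(C1C=CC=C1)C1C=CC=C1; N-bromosuccinimide, BrN1C(=O)CCC1=O
Why: Hydrozirconation adds Zr–H syn across the terminal alkyne with zirconium on the terminal carbon, and bromine then replaces zirconium with retention, so only the (E)-alkenyl bromide forms. The terminal alkyne reacts much faster than the 1,1-disubstituted alkene or the secondary bromide.

Step 10
Reactants: 15 (2S,3R,5R)-3-bromo-2-[(E)-2-bromoethenyl]-2-methyl-5-(prop-1-en-2-yl)oxolane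
Product: 17 (2S,3R,5R)-5-acetyl-3-bromo-2-[(E)-2-bromoethenyl]-2-methyloxolane, via ozonide 16 (not isolated)
Conditions: O3 (1.0 equiv, Sudan red 7B end-point), CH2Cl2, −78 °C; then PPh3, −78 °C → rt
Reagents that add atoms: ozone, [O-][O+]=O
Why: Ozonolysis with reductive work-up; the electron-rich 1,1-disubstituted alkene reacts with ozone far faster than the halogen-deactivated bromoalkene, and the dye end-point prevents over-oxidation. The neutral work-up avoids enolisation at C5.

Step 11
Reactants: 17 (2S,3R,5R)-5-acetyl-3-bromo-2-[(E)-2-bromoethenyl]-2-methyloxolane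
Product: 18 (2S,3R,5R)-3-bromo-2-[(E)-2-bromoethenyl]-5-[(2S)-1-chloro-2-hydroxypropan-2-yl]-2-methyloxolane
Conditions: ICH2Cl, iPrMgCl·LiCl, THF, −78 °C (ClCH2MgCl formed in situ); then 17, −78 °C; aq. NH4Cl at −78 °C
Reagents that add atoms: chloroiodomethane, ClCI
Why: Addition of a magnesium carbenoid to an α-alkoxy ketone under Cram chelate control: magnesium bridges the ketone oxygen and O1, and the chloromethyl group enters from the face of the C5 hydrogen, away from C4, giving the (2S)-chlorohydrin. The cold quench keeps the alkenyl and alkyl bromides untouched.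

Step 12
Reactants: 18 (2S,3R,5R)-3-bromo-2-[(E)-2-bromoethenyl]-5-[(2S)-1-chloro-2-hydroxypropan-2-yl]-2-methyloxolane
Product: 19 (2S,3R,5R)-3-bromo-2-[(E)-2-bromoethenyl]-2-methyl-5-[(2R)-2-methyloxiran-2-yl]oxolane
Conditions: K2CO3, MeOH, 0 °C → rt
Reagents that add atoms: none
Why: Intramolecular Williamson closure of the chlorohydrin; the tertiary C–O bond is not broken, so the configuration is kept (the descriptor changes from S to R only because of the priority rules).

Step 13
Reactants: 19 (2S,3R,5R)-3-bromo-2-[(E)-2-bromoethenyl]-2-methyl-5-[(2R)-2-methyloxiran-2-yl]oxolane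
Product: 20 (2S,3R,5R)-3-bromo-2-[(E)-2-bromoethenyl]-5-[(2S)-2-bromo-1-hydroxypropan-2-yl]-2-methyloxolane
Conditions: HBr (1.05 equiv, anhydrous), CH2Cl2, −78 °C
Reagents that add atoms: hydrogen bromide, Br
Why: Acid-mediated opening of a 2,2-disubstituted epoxide: bromide attacks the protonated epoxide at the tertiary carbon, which carries most of the positive charge, from the side opposite the C–O bond (borderline SN2, inversion). Low temperature and a non-ionising solvent should keep the opening stereospecific.

Step 14
Reactants: 20 (2S,3R,5R)-3-bromo-2-[(E)-2-bromoethenyl]-5-[(2S)-2-bromo-1-hydroxypropan-2-yl]-2-methyloxolane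
Product: 21 (2S,3R,5R)-3-bromo-2-[(E)-2-bromoethenyl]-5-[(2R)-2-bromo-1-chloropropan-2-yl]-2-methyloxolane
Conditions: PPh3, CCl4, CH2Cl2, 0 → 35 °C
Reagents that add atoms: carbon tetrachloride, ClC(Cl)(Cl)Cl
Why: Appel chlorination: chloride displaces triphenylphosphine oxide from the primary oxyphosphonium ion inside an ion pair in a non-ionising medium, the conditions that convert neopentyl-type alcohols without rearrangement. The tertiary centre is not involved (its descriptor changes from S to R only because CH2Cl now outranks C5).

## Compound list

1 | ethyl pyruvate | CCOC(=O)C(C)=O | starting material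
2 | (triisopropylsilyl)acetylene | C#C[Si](C(C)C)(C(C)C)C(C)C | starting material
3 | ethyl (2S)-2-hydroxy-2-methyl-4-(triisopropylsilyl)but-3-ynoate | CCOC(=O)[C@](C)(C#C[Si](C(C)C)(C(C)C)C(C)C)O | intermediate
4 | 3-bromo-2-methylpropene | CC(=C)CBr | starting material
5 | ethyl (2S)-2-methyl-2-[(2-methylprop-2-en-1-yl)oxy]-4-(triisopropylsilyl)but-3-ynoate | CCOC(=O)[C@](C)(C#C[Si](C(C)C)(C(C)C)C(C)C)OCC(C)=C | intermediate
6 | (2S)-2-methyl-2-[(2-methylprop-2-en-1-yl)oxy]-4-(triisopropylsilyl)but-3-ynoic acid | OC(=O)[C@](C)(C#C[Si](C(C)C)(C(C)C)C(C)C)OCC(C)=C | intermediate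
7 | (2S)-2-methyl-2-[(2-methylprop-2-en-1-yl)oxy]-4-(triisopropylsilyl)but-3-ynoyl chloride | ClC(=O)[C@](C)(C#C[Si](C(C)C)(C(C)C)C(C)C)OCC(C)=C | intermediate
8 | (3S)-1-diazo-3-methyl-3-[(2-methylprop-2-en-1-yl)oxy]-5-(triisopropylsilyl)pent-4-yn-2-one | [N-]=[N+]=CC(=O)[C@](C)(C#C[Si](C(C)C)(C(C)C)C(C)C)OCC(C)=C | intermediate
9 | (2S,5R)-2-methyl-5-(prop-1-en-2-yl)-2-[(triisopropylsilyl)ethynyl]oxolan-3-one (methyl cis to isopropenyl) | CC(=C)[C@H]1CC(=O)[C@](C)(C#C[Si](C(C)C)(C(C)C)C(C)C)O1 | intermediate
10 | (2S,3S,5R)-2-methyl-5-(prop-1-en-2-yl)-2-[(triisopropylsilyl)ethynyl]oxolan-3-ol (hydroxyl trans to methyl) | CC(=C)[C@H]1C[C@H](O)[C@](C)(C#C[Si](C(C)C)(C(C)C)C(C)C)O1 | intermediate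
11 | (2S,3S,5R)-2-ethynyl-2-methyl-5-(prop-1-en-2-yl)oxolan-3-ol | CC(=C)[C@H]1C[C@H](O)[C@](C)(C#C)O1 | intermediate
12 | (2S,3S,5R)-2-ethynyl-2-methyl-5-(prop-1-en-2-yl)oxolan-3-yl trifluoromethanesulfonate | CC(=C)[C@H]1C[C@H](OS(=O)(=O)C(F)(F)F)[C@](C)(C#C)O1 | intermediate
13 | (2S,3R,5R)-3-bromo-2-ethynyl-2-methyl-5-(prop-1-en-2-yl)oxolane (bromine cis to methyl) | CC(=C)[C@H]1C[C@@H](Br)[C@](C)(C#C)O1 | intermediate
14 | chlorobis(cyclopentadienyl)[(E)-2-[(2S,3R,5R)-3-bromo-2-methyl-5-(prop-1-en-2-yl)oxolan-2-yl]ethenyl]zirconium | CC(=C)[C@H]1C[C@@H](Br)[C@](C)(/C=C/[Zr](Cl)(C2C=CC=C2)C2C=CC=C2)O1 | intermediate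
15 | (2S,3R,5R)-3-bromo-2-[(E)-2-bromoethenyl]-2-methyl-5-(prop-1-en-2-yl)oxolane | CC(=C)[C@H]1C[C@@H](Br)[C@](C)(/C=C/Br)O1 | intermediate
16 | (2S,3R,5R)-3-bromo-2-[(E)-2-bromoethenyl]-2-methyl-5-(3-methyl-1,2,4-trioxolan-3-yl)oxolane (both epimers at the trioxolane carbon) | CC1(OCOO1)[C@H]2C[C@@H](Br)[C@](C)(/C=C/Br)O2 | intermediate
17 | (2S,3R,5R)-5-acetyl-3-bromo-2-[(E)-2-bromoethenyl]-2-methyloxolane | CC(=O)[C@H]1C[C@@H](Br)[C@](C)(/C=C/Br)O1 | intermediate
18 | (2S,3R,5R)-3-bromo-2-[(E)-2-bromoethenyl]-5-[(2S)-1-chloro-2-hydroxypropan-2-yl]-2-methyloxolane | C[C@@](O)(CCl)[C@H]1C[C@@H](Br)[C@](C)(/C=C/Br)O1 | intermediate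
19 | (2S,3R,5R)-3-bromo-2-[(E)-2-bromoethenyl]-2-methyl-5-[(2R)-2-methyloxiran-2-yl]oxolane | C[C@@]1(CO1)[C@H]2C[C@@H](Br)[C@](C)(/C=C/Br)O2 | intermediate
20 | (2S,3R,5R)-3-bromo-2-[(E)-2-bromoethenyl]-5-[(2S)-2-bromo-1-hydroxypropan-2-yl]-2-methyloxolane | C[C@](Br)(CO)[C@H]1C[C@@H](Br)[C@](C)(/C=C/Br)O1 | intermediate
21 | (2S,3R,5R)-3-bromo-2-[(E)-2-bromoethenyl]-5-[(2R)-2-bromo-1-chloropropan-2-yl]-2-methyloxolane | C[C@](Br)(CCl)[C@H]1C[C@@H](Br)[C@](C)(/C=C/Br)O1 | target

## Step count and least certain steps

Total step count: 14. Longest linear sequence: 14 steps, from ethyl pyruvate 1 to target 21.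

**Step 5 (key step).** The most likely failure is addition of the carbenoid to the electron-rich methallyl double bond in competition with C–H insertion, because cyclopropanation is intrinsically fast for rhodium carbenoids. The second is incomplete differentiation of the two O–CH2 hydrogens, because methyl and the silylalkyne at C2 differ only moderately in size, which would erode the cis relation at C5. The fallback keeps the same C4–C5 bond but changes the carbenoid to a stabilised acceptor/acceptor type and adds a thermodynamic handle.
- It sets out from acid 6, which is activated with carbonyldiimidazole and condensed with Mg(O2CCH2CO2CH2CH=CH2)2 to give prop-2-en-1-yl (4S)-4-methyl-4-[(2-methylprop-2-en-1-yl)oxy]-3-oxo-6-(triisopropylsilyl)hex-5-ynoate F1.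
- Diazo transfer with 4-acetamidobenzenesulfonyl azide and Et3N gives the 2-diazo derivative of that β-keto ester F2.
- Rh2(OAc)4 in refluxing CH2Cl2 closes the ring to prop-2-en-1-yl (2R,5S)-5-methyl-4-oxo-2-(prop-1-en-2-yl)-5-[(triisopropylsilyl)ethynyl]oxolane-3-carboxylate F3. This is the substrate class for which insertion next to ether oxygen is best documented and in which Wolff rearrangement does not occur.
- Because F3 is a β-alkoxy β-keto ester, its C5 configuration can be equilibrated with a mild base through reversible ring opening and oxa-Michael re-closure, towards the isomer with methyl and isopropenyl both pseudo-equatorial.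
- Pd(PPh3)4 and morpholine then remove the allyl ester with loss of CO2, and the route is rejoined at ketone 9.

**Step 6.** The catalyst must override the substrate: hydride delivery from the less hindered alkyne face (anti to the methyl and isopropenyl groups) would give the C3 epimer, and in this mismatched pairing the facial selectivity may be poor. The fallback accepts the substrate preference and corrects it by inversion. From ketone 9, LiBH(s-Bu)3 in THF at −78 °C gives (2S,3R,5R)-2-methyl-5-(prop-1-en-2-yl)-2-[(triisopropylsilyl)ethynyl]oxolan-3-ol F4 (hydroxyl cis to methyl). A Mitsunobu reaction with 4-nitrobenzoic acid, PPh3 and diisopropyl azodicarboxylate, in which the carboxylate enters from the open alkyne face, gives the (2S,3S,5R)-4-nitrobenzoate F5. Methanolysis with K2CO3 returns alcohol 10.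

**Step 8.** Bromide has to enter at a carbon next to the quaternary C2 and on the face that carries the methyl and isopropenyl groups. The most likely failure is elimination across C3–C4 to the 2,5-dihydrofuran, or ionisation of the triflate with 1,2-shift of a C2 substituent towards the oxygen-stabilised cation. Any route to this configuration must deliver bromide to that face, so the fallback changes the reaction type and not the trajectory. From alcohol 11, an Appel bromination (PPh3, CBr4, pyridine, toluene, 60 °C) generates bromide next to a neutral phosphine oxide leaving group inside an ion pair, with no free sulfonate that can ionise, and gives bromide 13 directly with inversion. No new isolated compound arises.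

**Step 13.** The tertiary epoxide carbon is inductively deactivated by the adjacent C5–O1 bond. Bromide may therefore open the epoxide at the CH2 carbon instead, or O1 may take part and lead to ring-expanded material. The fallback installs chlorine first and forms the tertiary bromide by Markovnikov addition, which is certain in constitution.
- From alkene 15, ene-type allylic chlorination with Ca(OCl)2 and solid CO2 in CH2Cl2/H2O gives (2S,3R,5R)-3-bromo-2-[(E)-2-bromoethenyl]-5-(3-chloroprop-1-en-2-yl)-2-methyloxolane F6.
- Addition of HBr in CH2Cl2 at −78 °C then gives target 21 directly, bypassing 16 to 20.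
- The price is that capture of the tertiary cation by bromide has no facial control, so the epimer at the side-chain carbon must be removed by chromatography.

**Step 14.** This is the least secure step after the key step. Ionisation of the activated primary oxygen can be assisted by the neighbouring tertiary bromine. The resulting bromonium ion would be opened by chloride at its tertiary carbon, which transposes the two halogens and gives the constitutional isomer with tertiary chloride and primary bromide. The fallback never activates a carbon next to the tertiary bromide. It sets out from chlorohydrin 18, in which chlorine is already on the primary carbon, and replaces the tertiary hydroxyl by bromide with Me3SiBr in CH2Cl2 at −40 → 0 °C, arriving at 21. The substitution runs through an ion pair, so inversion should predominate but will not be complete, and the epimer must be separated. No new isolated compound arises.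

## Further compounds

F1 | step 5 | prop-2-en-1-yl (4S)-4-methyl-4-[(2-methylprop-2-en-1-yl)oxy]-3-oxo-6-(triisopropylsilyl)hex-5-ynoate | C=CCOC(=O)CC(=O)[C@](C)(C#C[Si](C(C)C)(C(C)C)C(C)C)OCC(C)=C
F2 | step 5 | prop-2-en-1-yl (4S)-2-diazo-4-methyl-4-[(2-methylprop-2-en-1-yl)oxy]-3-oxo-6-(triisopropylsilyl)hex-5-ynoate | C=CCOC(=O)C(=[N+]=[N-])C(=O)[C@](C)(C#C[Si](C(C)C)(C(C)C)C(C)C)OCC(C)=C
F3 | step 5 | prop-2-en-1-yl (2R,5S)-5-methyl-4-oxo-2-(prop-1-en-2-yl)-5-[(triisopropylsilyl)ethynyl]oxolane-3-carboxylate (C3 epimers) | C=CCOC(=O)C1C(=O)[C@](C)(C#C[Si](C(C)C)(C(C)C)C(C)C)O[C@H]1C(C)=C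
F4 | step 6 | (2S,3R,5R)-2-methyl-5-(prop-1-en-2-yl)-2-[(triisopropylsilyl)ethynyl]oxolan-3-ol | CC(=C)[C@H]1C[C@@H](O)[C@](C)(C#C[Si](C(C)C)(C(C)C)C(C)C)O1
F5 | step 6 | (2S,3S,5R)-2-methyl-5-(prop-1-en-2-yl)-2-[(triisopropylsilyl)ethynyl]oxolan-3-yl 4-nitrobenzoate | CC(=C)[C@H]1C[C@H](OC(=O)c2ccc(cc2)[N+](=O)[O-])[C@](C)(C#C[Si](C(C)C)(C(C)C)C(C)C)O1
F0 | step 8 | none | none
F6 | step 13 | (2S,3R,5R)-3-bromo-2-[(E)-2-bromoethenyl]-5-(3-chloroprop-1-en-2-yl)-2-methyloxolane | ClCC(=C)[C@H]1C[C@@H](Br)[C@](C)(/C=C/Br)O1
F0 | step 14 | none | none
A1 | alternative 1 | 3-acetyl-5-[(2R)-2-bromo-1-chloropropan-2-yl]-2-methyl-2-[(trimethylsilyl)ethynyl]oxolane (acetyl, methyl and side chain all cis) | C[C@](Br)(CCl)[C@H]1C[C@@H](C(C)=O)[C@](C)(C#C[Si](C)(C)C)O1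
A2 | alternative 1 | 2-[(2R)-2-bromo-1-chloropropan-2-yl]-4-ethenyl-4,5-dimethyl-5-[(trimethylsilyl)ethynyl]-1,3-dioxolane (alkynyl carbinol carbon as drawn; acetal and vinyl carbinol carbons left open, both are lost in the key step) | C[C@](Br)(CCl)C1OC(C)(C=C)[C@](C)(C#C[Si](C)(C)C)O1
A3 | alternative 2 | (2S,5R)-2-ethenyl-2-methyl-5-(2-methyl-1,3-dioxolan-2-yl)-2,5-dihydrofuran (methyl cis to the C5 substituent) | CC1(OCCO1)[C@H]2C=C[C@](C)(C=C)O2
A4 | alternative 2 | 2-methyl-2-[(1R)-1-[(3-methylpenta-1,4-dien-3-yl)oxy]prop-2-en-1-yl]-1,3-dioxolane | CC1(OCCO1)[C@@H](C=C)OC(C)(C=C)C=C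
A5 | alternative 3 | (4S,5S)-4-(benzyloxy)-5-ethenyl-5-methyloxolan-2-one (benzyloxy trans to methyl) | O=C1C[C@H](OCc2ccccc2)[C@](C)(C=C)O1
A6 | alternative 3 | (2S,3S)-3-(benzyloxy)-2-ethenyl-2-methylcyclobutan-1-one | O=C1C[C@H](OCc2ccccc2)[C@]1(C)C=C
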